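**Two ends.** The ratio of G to J rises with the charge: at 10.0 h G holds 54.6% of G plus J in the green run, less than the 67.4% of the red run.

| setting | green | red | flask |
|---|---|---|---|
| D | 20 mM | 82 mM | 41 mM |
| remark | run made earlier | run made earlier |  |
| time |  |  | 12 h |

| run | time / h | G / % | J / % |
|---|---|---|---|
| green | 0.833 | 20.1 | 10.2 |
| green | 1.33 | 26.3 | 14.2 |
| green | 2.00 | 35.8 | 18.1 |
| green | 2.50 | 40.1 | 24.9 |
| green | 4.00 | 48.2 | 32.2 |
| green | 6.00 | 53.7 | 36.0 |
| green | 10.0 | 51.0 | 42.4 |
| red | 1.33 | 27.3 | 13.5 |
| red | 3.00 | 44.8 | 21.3 |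
| red | 4.00 | 50.2 | 26.4 |
| red | 6.00 | 58.9 | 27.4 |
| red | 8.00 | 59.5 | 29.5 |
| red | 10.0 | 62.3 | 30.2 |

(each reading ± 1 percentage point)

* share of G in G plus J at 2.0 min
* share of G in G plus J at 12 h

- in percentages every species weighs as the D in it: one E counts as two
- for G the Z are counted in
- as a solid, counted per litre of solution: Z
- candidate steps: D <-> Q; D -> G; Q -> J; G <-> J; D + G -> E; Z <-> G

**Mean drain.** Suppose that Z holds dissolved G at one level, so that G leaks to J at one absolute rate in both runs. The share then falls with time over charge, and the two ends give 0.337 mM h⁻¹. This is the drain, the mean rate at which G turns into J, taken as constant over the run.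

**Zero-drain share.** Adding the red run's loss back gives 71.5%, the kinetic selectivity read from these runs.

**The flask.** Over 12 h the drain takes 9.9 percentage points from the share, leaving 61.6%. At 2.0 min it has had far less time than at 12 h, so the reckoning here puts that share at 71.5% or above. The earliest reading, at 0.833 h, comes later than that and cannot say how far above.

**Weak link.** A real drain need not be steady, so the mean was reckoned again from the readings at 6.00 h. They give 0.370 mM h⁻¹ and a flask share of 60.1%, so the curve's shape moves the answer by 1.5 points.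

**Forecast.** The forecast gave 85% (from 69% to 97%) and 60% (from 55% to 65%), slightly lower than 61.6% at the late time, holding that “Z crystals hold dissolved G near saturation”.

**Result.** The flask gives 81.9% at 2.0 min and 62.2% at 12 h, when Z stands at 55.1% of the charge within G's 58.5%.

    D ⇌ Q (K = 0.0330, k = 0.0291 min⁻¹)
    D → G (k = 0.00519 min⁻¹)
    Q → J (k = 0.0656 min⁻¹)
    G ⇌ J (K = 18.0, k = 0.00477 min⁻¹)
    D + G → E (k = 0.100 M⁻¹ min⁻¹)
    Z ⇌ G, rate k6*(cs6 - [G]) while solid is left; crystals form when [G] > cs6 (solubility = 1.40 mM, k = 0.127 min⁻¹)

A neighbour charged with 10 mM loses 40 points by the same drain, which leaves 31.1%; that flask gives 30.3%.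

The data come from a simulation on assumed constants; scatter was added.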